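**Plan**

- Retrosynthesis: the feruloyl ester bond at C9–O is cut first (ferulic acid), then the C7'–aryl bond (guaiacyl Grignard reagent onto a lactol), then the two oxolane bonds O1–C5 and C3–C4 in one annulation.
- Enabling feature: O1–C2(syringyl)–C3 with C9 on C3 is the footprint of a trans aryl vinyl epoxide (inner vinyl carbon = C9). C5H2–C4 with C7' is the footprint of diethyl methylenemalonate (one ester becomes C7', the other is discarded).
- Forward: sinapic acid → Sharpless epoxy alcohol → vinyl epoxide; a palladium-catalysed [3+2] annulation closes the oxolane, the only ring of the target.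
- Then: vinyl → C9–OH, which lactonises onto C4 (temporary ring); Krapcho; lactol; aryl Grignard; hydrogenolysis of the C7' oxygen and benzyl ethers; Mitsunobu esterification with ferulic acid.
- Stereochemistry: C2 from the Sharpless epoxidation; C3 from double inversion at the allylic carbon (2,3-trans); C4 from the cis ring fusion of the C9–O–C7' lactone, which forces C7' cis to C9.

Key step: step 6

Remark: diethyl methylenemalonate is taken as a commercial reagent and is distilled from its stabiliser just before use; oxolane atoms are numbered O1, C2 (syringyl carbon), C3, C4, C5 throughout, with C9 on C3 and C7' on C4.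

**Route**

Step 1
Reactants: 1 sinapic acid
Product: 2 benzyl (2E)-3-[4-(benzyloxy)-3,5-dimethoxyphenyl]prop-2-enoate
Conditions: BnBr (2.4 equiv), K2CO3, DMF, 60 °C
Reagents that add atoms: benzyl bromide, BrCc1ccccc1
Why: Williamson etherification of the hindered phenoxide and O-alkylation of the carboxylate occur in one pot and leave the E alkene untouched.

Step 2
Reactants: 2 benzyl (2E)-3-[4-(benzyloxy)-3,5-dimethoxyphenyl]prop-2-enoate
Product: 3 (2E)-3-[4-(benzyloxy)-3,5-dimethoxyphenyl]prop-2-en-1-ol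
Conditions: iBu2AlH (3 equiv), CH2Cl2, −78 → 0 °C; aq. potassium sodium tartrate
Reagents that add atoms: none
Why: Hydride reduction of an α,β-unsaturated ester with iBu2AlH is a clean 1,2-reduction to the allylic alcohol, and the aryl benzyl ether is inert.

Step 3
Reactants: 3 (2E)-3-[4-(benzyloxy)-3,5-dimethoxyphenyl]prop-2-en-1-ol
Product: 4 [(2R,3R)-3-[4-(benzyloxy)-3,5-dimethoxyphenyl]oxiran-2-yl]methanol
Conditions: Ti(OiPr)4 (10 mol%), D-(−)-diethyl tartrate (12 mol%), tBuOOH, 4 Å MS, CH2Cl2, −20 °C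
Reagents that add atoms: tert-butyl hydroperoxide, CC(C)(C)OO
Why: Sharpless asymmetric epoxidation; the D-(−)-tartrate titanium complex delivers oxygen to the alkene face that gives the (2R,3R)-epoxy alcohol (the natural tartrate gives 2S,3S with E-cinnamyl alcohols), which fixes the aryl-bearing carbon (later C2), and the E alkene gives the trans epoxide.

Step 4
Reactants: 4 [(2R,3R)-3-[4-(benzyloxy)-3,5-dimethoxyphenyl]oxiran-2-yl]methanol
Product: 5 (2S,3R)-3-[4-(benzyloxy)-3,5-dimethoxyphenyl]oxirane-2-carbaldehyde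
Conditions: SO3·pyridine, DMSO, iPr2NEt, CH2Cl2, 0 °C
Reagents that add atoms: none
Why: Parikh–Doering oxidation is non-acidic and runs at 0 °C, so the acid-sensitive aryl epoxide and both stereocentres should survive (the descriptor at C2 changes only through priorities).

Step 5
Reactants: 5 (2S,3R)-3-[4-(benzyloxy)-3,5-dimethoxyphenyl]oxirane-2-carbaldehyde
Product: 6 (2R,3R)-2-[4-(benzyloxy)-3,5-dimethoxyphenyl]-3-ethenyloxirane
Conditions: Ph3PCH3Br, KN(SiMe3)2, THF, −78 → 0 °C
Reagents that add atoms: methyltriphenylphosphonium bromide, C[P+](c1ccccc1)(c1ccccc1)c1ccccc1.[Br-]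
Why: Wittig methylenation with the non-stabilised ylide is fast at low temperature, and the aldehyde α-carbon is an epoxide carbon that does not epimerise under these conditions.

Step 6
Reactants: 6 (2R,3R)-2-[4-(benzyloxy)-3,5-dimethoxyphenyl]-3-ethenyloxirane; 7 diethyl methylenemalonate
Product: 8 diethyl (2S,3S)-2-[4-(benzyloxy)-3,5-dimethoxyphenyl]-3-ethenyloxolane-4,4-dicarboxylate
Conditions: Pd2(dba)3·CHCl3 (2.5 mol%), 1,2-bis(diphenylphosphino)ethane (6 mol%), THF, rt; 6 and 7 (1.3 equiv) co-added over 2 h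
Reagents that add atoms: none
Why: Zerovalent palladium attacks the vinyl group of 6 anti to the allylic C3–O bond and opens the strained ring to a π-allylpalladium alkoxide zwitterion, leaving the benzylic C2–O bond and its configuration untouched; the alkoxide adds to the unsubstituted CH2 of 7 (oxa-Michael, O1–C5) and the malonate carbanion so formed attacks the nearer allyl carbon anti to the metal (C3–C4), which releases the catalyst. The closest known reaction type is the palladium-catalysed [3+2] cycloaddition of vinyl epoxides with doubly activated alkenes to give 3-vinyloxolanes. The oxolane closes in a 5-exo attack on the allyl unit, which is kinetically preferred over attack at the distal terminus (seven-membered ring). The new C3 stereocentre is controlled by C2: two inversions amount to net retention of the trans epoxide relationship, and any π–σ–π face exchange of the allyl unit before closure also drains to the 2,3-trans ring because the cis transition state presses the allyl unit against the C2 aryl group. The step needs ring closure to outrun anionic oligomerisation of 7 and β-hydride isomerisation of the zwitterion to an enone; co-addition of 6 and 7 keeps both the free acceptor and the untrapped zwitterion at low concentration, and the tethered carbanion–allyl cation pair closes intramolecularly. C4 is not yet stereogenic because its two esters are identical.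

Step 7
Reactants: 8 diethyl (2S,3S)-2-[4-(benzyloxy)-3,5-dimethoxyphenyl]-3-ethenyloxolane-4,4-dicarboxylate
Product: 11 ethyl (1R,5R,6S)-6-[4-(benzyloxy)-3,5-dimethoxyphenyl]-2-oxo-3,7-dioxabicyclo[3.3.0]octane-1-carboxylate, via formyl diester 9 (not isolated), via hydroxy diester 10 (not isolated)
Conditions: O3, CH2Cl2/MeOH (4:1), −78 °C, stopped at first blue tinge; NaBH4, −78 → 0 °C; then PPTS (cat.), toluene, 50 °C
Reagents that add atoms: ozone, [O-][O+]=O
Why: Ozonolysis with reductive borohydride work-up cuts the vinyl group (much more reactive to ozone than the alkoxy arenes) to the C9 hydroxymethyl group, which can reach only the ester on its own face of C4 and closes the cis-fused γ-lactone by transesterification, so the lactone carbonyl (C7') is cis to C9.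

Step 8
Reactants: 11 ethyl (1R,5R,6S)-6-[4-(benzyloxy)-3,5-dimethoxyphenyl]-2-oxo-3,7-dioxabicyclo[3.3.0]octane-1-carboxylate
Product: 12 (1R,5R,6S)-6-[4-(benzyloxy)-3,5-dimethoxyphenyl]-3,7-dioxabicyclo[3.3.0]octan-2-one
Conditions: LiCl, H2O, DMSO, 150 °C
Reagents that add atoms: none
Why: Krapcho dealkoxycarbonylation of an α-ethoxycarbonyl γ-lactone; the lactone enolate can be protonated only to the cis-fused bicycle, which sets C4–H with C7' cis to C9.

Step 9
Reactants: 12 (1R,5R,6S)-6-[4-(benzyloxy)-3,5-dimethoxyphenyl]-3,7-dioxabicyclo[3.3.0]octan-2-one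
Product: 13 (1R,5R,6S)-6-[4-(benzyloxy)-3,5-dimethoxyphenyl]-3,7-dioxabicyclo[3.3.0]octan-2-ol (both lactol epimers)
Conditions: iBu2AlH (1.1 equiv), CH2Cl2, −78 °C; aq. potassium sodium tartrate
Reagents that add atoms: none
Why: Partial reduction of a γ-lactone to the lactol stops at the aluminium hemiacetal at −78 °C, and no other carbonyl group is present.

Step 10
Reactants: 14 4-bromo-2-methoxyphenol
Product: 15 1-(benzyloxy)-4-bromo-2-methoxybenzene
Conditions: BnBr, K2CO3, acetone, reflux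
Reagents that add atoms: benzyl bromide, BrCc1ccccc1
Why: Williamson ether synthesis on an unhindered phenol.

Step 11
Reactants: 13 (1R,5R,6S)-6-[4-(benzyloxy)-3,5-dimethoxyphenyl]-3,7-dioxabicyclo[3.3.0]octan-2-ol; 15 1-(benzyloxy)-4-bromo-2-methoxybenzene
Product: 18 {(2S,3R,4R)-4-{acetoxy[4-(benzyloxy)-3-methoxyphenyl]methyl}-2-[4-(benzyloxy)-3,5-dimethoxyphenyl]oxolan-3-yl}methyl acetate (C7' epimers), via arylmagnesium bromide 16 (not isolated), via diol 17 (not isolated)
Conditions: 15 (3.5 equiv), Mg, THF, 50 °C; add 13, 0 °C → rt; then Ac2O, DMAP, 0 °C → rt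
Reagents that add atoms: acetic anhydride, CC(=O)OC(C)=O
Why: Grignard addition to a lactol: the first equivalent of 16 deprotonates 13, the ring-opened alkoxy aldehyde is arylated at C7' faster than it enolises at C4, and the bis(magnesium alkoxide) of 17 is acetylated in the same flask; the C7' carbinol epimers do not matter because this oxygen is removed in step 12.

Step 12
Reactants: 18 {(2S,3R,4R)-4-{acetoxy[4-(benzyloxy)-3-methoxyphenyl]methyl}-2-[4-(benzyloxy)-3,5-dimethoxyphenyl]oxolan-3-yl}methyl acetate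
Product: 20 {(2S,3R,4R)-2-(4-hydroxy-3,5-dimethoxyphenyl)-4-[(4-hydroxy-3-methoxyphenyl)methyl]oxolan-3-yl}methanol, via monoacetate 19 (not isolated)
Conditions: H2 (1 atm), Pd/C, EtOAc, rt; filter; K2CO3, MeOH, 0 °C
Reagents that add atoms: none
Why: Palladium-catalysed hydrogenolysis should cleave the two aryl benzyl ethers and the C7'–OAc bond (a benzylic acetate on a para-oxygenated ring, a far better leaving group than the ring alkoxide at C2) at 1 atm in a non-nucleophilic solvent while the C2–O1 bond persists, and base-catalysed methanolysis then frees C9–OH; C4 is not touched, so the cis C9/C7' relation is kept.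

Step 13
Reactants: 20 {(2S,3R,4R)-2-(4-hydroxy-3,5-dimethoxyphenyl)-4-[(4-hydroxy-3-methoxyphenyl)methyl]oxolan-3-yl}methanol; 21 ferulic acid
Product: 22 {(2S,3R,4R)-2-(4-hydroxy-3,5-dimethoxyphenyl)-4-[(4-hydroxy-3-methoxyphenyl)methyl]oxolan-3-yl}methyl (2E)-3-(4-hydroxy-3-methoxyphenyl)prop-2-enoate
Conditions: PPh3, diisopropyl azodicarboxylate, THF, 0 °C → rt
Reagents that add atoms: none
Why: Mitsunobu esterification; the carboxylic acid is by far the most acidic pronucleophile, so the carboxylate rather than any of the three phenols should displace the oxyphosphonium of the only aliphatic alcohol, C9 is not stereogenic, and the E alkene is unaffected.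

**Compound list**

1 | sinapic acid, (2E)-3-(4-hydroxy-3,5-dimethoxyphenyl)prop-2-enoic acid | COc1cc(/C=C/C(=O)O)cc(OC)c1O | starting material
2 | benzyl (2E)-3-[4-(benzyloxy)-3,5-dimethoxyphenyl]prop-2-enoate | COc1cc(/C=C/C(=O)OCc2ccccc2)cc(OC)c1OCc1ccccc1 | intermediate
3 | (2E)-3-[4-(benzyloxy)-3,5-dimethoxyphenyl]prop-2-en-1-ol | COc1cc(/C=C/CO)cc(OC)c1OCc1ccccc1 | intermediate
4 | [(2R,3R)-3-[4-(benzyloxy)-3,5-dimethoxyphenyl]oxiran-2-yl]methanol | OC[C@H]1O[C@@H]1c1cc(OC)c(OCc2ccccc2)c(OC)c1 | intermediate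
5 | (2S,3R)-3-[4-(benzyloxy)-3,5-dimethoxyphenyl]oxirane-2-carbaldehyde | O=C[C@H]1O[C@@H]1c1cc(OC)c(OCc2ccccc2)c(OC)c1 | intermediate
6 | (2R,3R)-2-[4-(benzyloxy)-3,5-dimethoxyphenyl]-3-ethenyloxirane (trans) | C=C[C@H]1O[C@@H]1c1cc(OC)c(OCc2ccccc2)c(OC)c1 | intermediate
7 | diethyl methylenemalonate (diethyl 2-methylidenepropanedioate) | C=C(C(=O)OCC)C(=O)OCC | starting material
8 | diethyl (2S,3S)-2-[4-(benzyloxy)-3,5-dimethoxyphenyl]-3-ethenyloxolane-4,4-dicarboxylate (2,3-trans) | C=C[C@H]1C(C(=O)OCC)(C(=O)OCC)CO[C@@H]1c1cc(OC)c(OCc2ccccc2)c(OC)c1 | intermediate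
9 | diethyl (2S,3S)-2-[4-(benzyloxy)-3,5-dimethoxyphenyl]-3-formyloxolane-4,4-dicarboxylate (not isolated) | O=C[C@H]1C(C(=O)OCC)(C(=O)OCC)CO[C@@H]1c1cc(OC)c(OCc2ccccc2)c(OC)c1 | intermediate
10 | diethyl (2S,3R)-2-[4-(benzyloxy)-3,5-dimethoxyphenyl]-3-(hydroxymethyl)oxolane-4,4-dicarboxylate (not isolated) | OC[C@H]1C(C(=O)OCC)(C(=O)OCC)CO[C@@H]1c1cc(OC)c(OCc2ccccc2)c(OC)c1 | intermediate
11 | ethyl (1R,5R,6S)-6-[4-(benzyloxy)-3,5-dimethoxyphenyl]-2-oxo-3,7-dioxabicyclo[3.3.0]octane-1-carboxylate (cis-fused) | O=C1OC[C@H]2[C@]1(C(=O)OCC)CO[C@@H]2c1cc(OC)c(OCc2ccccc2)c(OC)c1 | intermediate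
12 | (1R,5R,6S)-6-[4-(benzyloxy)-3,5-dimethoxyphenyl]-3,7-dioxabicyclo[3.3.0]octan-2-one (cis-fused) | O=C1OC[C@H]2[C@@H]1CO[C@@H]2c1cc(OC)c(OCc2ccccc2)c(OC)c1 | intermediate
13 | (1R,5R,6S)-6-[4-(benzyloxy)-3,5-dimethoxyphenyl]-3,7-dioxabicyclo[3.3.0]octan-2-ol (both lactol epimers) | OC1OC[C@H]2[C@@H]1CO[C@@H]2c1cc(OC)c(OCc2ccccc2)c(OC)c1 | intermediate
14 | 4-bromo-2-methoxyphenol | COc1cc(Br)ccc1O | starting material
15 | 1-(benzyloxy)-4-bromo-2-methoxybenzene | COc1cc(Br)ccc1OCc1ccccc1 | intermediate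
16 | [4-(benzyloxy)-3-methoxyphenyl]magnesium bromide (not isolated) | COc1cc([Mg]Br)ccc1OCc1ccccc1 | intermediate
17 | {(2S,3R,4R)-2-[4-(benzyloxy)-3,5-dimethoxyphenyl]-4-{[4-(benzyloxy)-3-methoxyphenyl](hydroxy)methyl}oxolan-3-yl}methanol (C7' epimers; not isolated) | OC[C@H]1[C@@H](C(O)c2ccc(OCc3ccccc3)c(OC)c2)CO[C@@H]1c1cc(OC)c(OCc2ccccc2)c(OC)c1 | intermediate
18 | {(2S,3R,4R)-4-{acetoxy[4-(benzyloxy)-3-methoxyphenyl]methyl}-2-[4-(benzyloxy)-3,5-dimethoxyphenyl]oxolan-3-yl}methyl acetate (C7' epimers) | CC(=O)OC[C@H]1[C@@H](C(OC(C)=O)c2ccc(OCc3ccccc3)c(OC)c2)CO[C@@H]1c1cc(OC)c(OCc2ccccc2)c(OC)c1 | intermediate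
19 | {(2S,3R,4R)-2-(4-hydroxy-3,5-dimethoxyphenyl)-4-[(4-hydroxy-3-methoxyphenyl)methyl]oxolan-3-yl}methyl acetate (not isolated) | CC(=O)OC[C@H]1[C@@H](Cc2ccc(O)c(OC)c2)CO[C@@H]1c1cc(OC)c(O)c(OC)c1 | intermediate
20 | {(2S,3R,4R)-2-(4-hydroxy-3,5-dimethoxyphenyl)-4-[(4-hydroxy-3-methoxyphenyl)methyl]oxolan-3-yl}methanol | OC[C@H]1[C@@H](Cc2ccc(O)c(OC)c2)CO[C@@H]1c1cc(OC)c(O)c(OC)c1 | intermediate
21 | ferulic acid, (2E)-3-(4-hydroxy-3-methoxyphenyl)prop-2-enoic acid | COc1cc(/C=C/C(=O)O)ccc1O | starting material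
22 | {(2S,3R,4R)-2-(4-hydroxy-3,5-dimethoxyphenyl)-4-[(4-hydroxy-3-methoxyphenyl)methyl]oxolan-3-yl}methyl (2E)-3-(4-hydroxy-3-methoxyphenyl)prop-2-enoate | COc1cc(/C=C/C(=O)OC[C@H]2[C@@H](Cc3ccc(O)c(OC)c3)CO[C@@H]2c2cc(OC)c(O)c(OC)c2)ccc1O | target

**Step count**

Total: 13 steps. Longest linear sequence: 12 steps (steps 1–9 and 11–13 from sinapic acid); step 10 is the one-step side branch.

**Steps most likely to fail**

1. Step 6. The malonate carbanion or the alkoxide may start anionic oligomerisation of 7 faster than the ring closes, the zwitterion may isomerise by β-hydride loss, or closure on the wrong allyl face may erode the 2,3-trans selectivity.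
Fallback, from 6 back to 8: the two bond formations are separated. Palladium-catalysed 1,4-addition of acetic acid to 6 (Pd(PPh3)4, AcOH, THF, 0 °C) should give (2E,4S)-4-[4-(benzyloxy)-3,5-dimethoxyphenyl]-4-hydroxybut-2-en-1-yl acetate F1 with the benzylic centre untouched. Its sodium alkoxide (NaH, THF, −78 °C) is treated with 7 added slowly and quenched cold with AcOH to give diethyl 2-({[(1S,2E)-4-acetoxy-1-[4-(benzyloxy)-3,5-dimethoxyphenyl]but-2-en-1-yl]oxy}methyl)propanedioate F2. An intramolecular Tsuji–Trost alkylation of F2 (Pd2(dba)3·CHCl3, the matched enantiomer of the DACH-phenyl Trost ligand, N,O-bis(trimethylsilyl)acetamide, KOAc cat., CH2Cl2) then closes C3–C4 in the same 5-exo mode under ligand control of the allyl face and returns to 8.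

2. Step 12. Hydrogenolysis may go too far and open the C2–O1 ring bond once the syringyl phenol is free, or the labile benzylic acetate may solvolyse through a quinone methide before it is reduced.
Fallback, from 18 back to 19: deoxygenation and debenzylation are done by two different mechanisms. Ionic hydrogenation of 18 (Et3SiH, BF3·OEt2, CH2Cl2, −78 °C) ionises only the benzylic acetate and reduces the C7' cation (the trans C2 aryl group cannot capture it) to {(2S,3R,4R)-2-[4-(benzyloxy)-3,5-dimethoxyphenyl]-4-{[4-(benzyloxy)-3-methoxyphenyl]methyl}oxolan-3-yl}methyl acetate F3. A short hydrogenolysis (H2, Pd/C, EtOAc), which now has only the two aryl benzyl ethers to cleave, returns to 19, and the methanolysis of step 12 follows.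

3. Step 13. Phenol O-alkylation may compete, or displacement at the β-branched C9 may be slow enough for the betaine to be consumed in side reactions.
Fallback, from 20 back to 22: the ester is made by acyl transfer on a phenol-protected alcohol. Silylation of 20 (tert-butyldimethylsilyl chloride, imidazole, DMF) gives the tris(silyl ether) tert-butyl{[(2S,3R,4R)-2-[4-(tert-butyldimethylsilyloxy)-3,5-dimethoxyphenyl]-4-{[4-(tert-butyldimethylsilyloxy)-3-methoxyphenyl]methyl}oxolan-3-yl]methoxy}dimethylsilane F4, and PPTS in MeOH removes only the alkyl silyl ether (aryl silyl ethers are acid-stable) to give {(2S,3R,4R)-2-[4-(tert-butyldimethylsilyloxy)-3,5-dimethoxyphenyl]-4-{[4-(tert-butyldimethylsilyloxy)-3-methoxyphenyl]methyl}oxolan-3-yl}methanol F5. In parallel 21 is silylated twice to tert-butyldimethylsilyl (2E)-3-[4-(tert-butyldimethylsilyloxy)-3-methoxyphenyl]prop-2-enoate F6, whose silyl ester is hydrolysed (aqueous AcOH, THF) to (2E)-3-[4-(tert-butyldimethylsilyloxy)-3-methoxyphenyl]prop-2-enoic acid F7. Steglich esterification of F5 with F7 (EDC·HCl, DMAP, CH2Cl2) gives {(2S,3R,4R)-2-[4-(tert-butyldimethylsilyloxy)-3,5-dimethoxyphenyl]-4-{[4-(tert-butyldimethylsilyloxy)-3-methoxyphenyl]methyl}oxolan-3-yl}methyl (2E)-3-[4-(tert-butyldimethylsilyloxy)-3-methoxyphenyl]prop-2-enoate F8, and Et3N·3HF in THF frees the three phenols to return to 22.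

**Further compounds**

F1 | step 6 | (2E,4S)-4-[4-(benzyloxy)-3,5-dimethoxyphenyl]-4-hydroxybut-2-en-1-yl acetate | CC(=O)OC/C=C/[C@H](O)c1cc(OC)c(OCc2ccccc2)c(OC)c1
F2 | step 6 | diethyl 2-({[(1S,2E)-4-acetoxy-1-[4-(benzyloxy)-3,5-dimethoxyphenyl]but-2-en-1-yl]oxy}methyl)propanedioate | CCOC(=O)C(CO[C@@H](/C=C/COC(C)=O)c1cc(OC)c(OCc2ccccc2)c(OC)c1)C(=O)OCC
F3 | step 12 | {(2S,3R,4R)-2-[4-(benzyloxy)-3,5-dimethoxyphenyl]-4-{[4-(benzyloxy)-3-methoxyphenyl]methyl}oxolan-3-yl}methyl acetate | CC(=O)OC[C@H]1[C@@H](Cc2ccc(OCc3ccccc3)c(OC)c2)CO[C@@H]1c1cc(OC)c(OCc2ccccc2)c(OC)c1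
F4 | step 13 | tert-butyl{[(2S,3R,4R)-2-[4-(tert-butyldimethylsilyloxy)-3,5-dimethoxyphenyl]-4-{[4-(tert-butyldimethylsilyloxy)-3-methoxyphenyl]methyl}oxolan-3-yl]methoxy}dimethylsilane | CC(C)(C)[Si](C)(C)OC[C@H]1[C@@H](Cc2ccc(O[Si](C)(C)C(C)(C)C)c(OC)c2)CO[C@@H]1c1cc(OC)c(O[Si](C)(C)C(C)(C)C)c(OC)c1
F5 | step 13 | {(2S,3R,4R)-2-[4-(tert-butyldimethylsilyloxy)-3,5-dimethoxyphenyl]-4-{[4-(tert-butyldimethylsilyloxy)-3-methoxyphenyl]methyl}oxolan-3-yl}methanol | OC[C@H]1[C@@H](Cc2ccc(O[Si](C)(C)C(C)(C)C)c(OC)c2)CO[C@@H]1c1cc(OC)c(O[Si](C)(C)C(C)(C)C)c(OC)c1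
F6 | step 13 | tert-butyldimethylsilyl (2E)-3-[4-(tert-butyldimethylsilyloxy)-3-methoxyphenyl]prop-2-enoate | COc1cc(/C=C/C(=O)O[Si](C)(C)C(C)(C)C)ccc1O[Si](C)(C)C(C)(C)C
F7 | step 13 | (2E)-3-[4-(tert-butyldimethylsilyloxy)-3-methoxyphenyl]prop-2-enoic acid | COc1cc(/C=C/C(=O)O)ccc1O[Si](C)(C)C(C)(C)C
F8 | step 13 | {(2S,3R,4R)-2-[4-(tert-butyldimethylsilyloxy)-3,5-dimethoxyphenyl]-4-{[4-(tert-butyldimethylsilyloxy)-3-methoxyphenyl]methyl}oxolan-3-yl}methyl (2E)-3-[4-(tert-butyldimethylsilyloxy)-3-methoxyphenyl]prop-2-enoate | COc1cc(/C=C/C(=O)OC[C@H]2[C@@H](Cc3ccc(O[Si](C)(C)C(C)(C)C)c(OC)c3)CO[C@@H]2c2cc(OC)c(O[Si](C)(C)C(C)(C)C)c(OC)c2)ccc1O[Si](C)(C)C(C)(C)C
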